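The route rests on cutting ring B at C5–C10 and C8–C9. Ring B carries oxygen at C6 and C8, flanking C7, and C5/C10 are the fusion atoms; this is the retron of a 1-alkoxy-3-silyloxy diene (C5–C8) adding to a tethered (E)-enoate (C9=C10). One intramolecular Diels–Alder reaction closes rings A and B, forms both bonds and sets C5, C9 and C10 from the single stereocentre C4, giving the 6-oxo-7-ene. The precursor is an acyclic trienoate with a (Z)-silyl dienol ether and a quaternary C4 bearing C18 as a dioxolane-masked aldehyde. The butenolide side chain is added late by B-alkyl Suzuki coupling.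

Key step: step 12

Remarks on the chemistry (assumptions):
- Atom labels: decalin C1–C10 as in labdanes (C4 quaternary, C18 its α one-carbon substituent, C5/C10 ring fusion), side chain C11–C16 from C9 to the butenolide CH–O carbon; α is the face opposite the C10 methyl.
- C18 is carried from step 8 as a 1,3-dioxolane: it is branched at the carbon on C4 (larger equatorial preference than a CH2O group), already at the aldehyde level, and inert to Li/NH3, which an aryl silyl ether is not.
- The diene alkoxy group is ethoxy, matching the ethyl ester so that step 10 cannot transesterify; it is lost in step 12.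
- In step 24 the two free hydroxyls are taken to be O-borylated reversibly by excess 9-BBN and released by the aqueous base; 39 is drawn with free hydroxyls.
- The target is written as the open 6-hydroxy-18-aldehyde; equilibration with the 18,6-lactol would not change the route.

Step 1
Reactants: 1 2-(3-chloropropyl)-2-methyl-1,3-dioxolane; 2 ethyl but-2-ynoate
Product: 5 ethyl (E)-3-methyl-6-(2-methyl-1,3-dioxolan-2-yl)hex-2-enoate, via Grignard reagent 3 (not isolated), via alkylcopper 4 (not isolated)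
Conditions: Mg, THF, reflux; CuI, −78 °C; then 2, −78 °C; aq. NH4Cl
Reagents that add atoms: none
Why: Carbocupration (syn conjugate addition of the alkylcopper to the ynoate, quenched cold) should place the alkyl chain trans to the ester and so fix the (E)-trisubstituted alkene whose geometry later controls C4.

Step 2
Reactants: 5 ethyl (E)-3-methyl-6-(2-methyl-1,3-dioxolan-2-yl)hex-2-enoate
Product: 7 (E)-4-methyl-7-(2-methyl-1,3-dioxolan-2-yl)hept-3-en-2-one, via Weinreb amide 6 (not isolated)
Conditions: MeNHOMe·HCl, i-PrMgCl, THF, −20 °C; then MeMgBr, 0 °C; aq. NH4Cl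
Reagents that add atoms: methylmagnesium bromide, C[Mg]Br
Why: Weinreb ketone synthesis in one pot should stop at the methyl ketone through the chelated tetrahedral intermediate, leaving alkene geometry and ketal untouched.

Step 3
Reactants: 7 (E)-4-methyl-7-(2-methyl-1,3-dioxolan-2-yl)hept-3-en-2-one
Product: 8 (2R,3E)-4-methyl-7-(2-methyl-1,3-dioxolan-2-yl)hept-3-en-2-ol
Conditions: (S)-2-methyl-CBS-oxazaborolidine (10 mol %), BH3·SMe2, THF, −30 °C
Reagents that add atoms: none
Why: Corey–Bakshi–Shibata reduction with the (S)-oxazaborolidine should deliver hydride to the face that gives the (R)-allylic alcohol, the alkenyl group acting as the large substituent.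

Step 4
Reactants: 8 (2R,3E)-4-methyl-7-(2-methyl-1,3-dioxolan-2-yl)hept-3-en-2-ol; 9 triethyl orthoacetate
Product: 11 ethyl (3R,4E)-3-methyl-3-[3-(2-methyl-1,3-dioxolan-2-yl)propyl]hex-4-enoate, via ketene acetal 10 (not isolated)
Conditions: EtCO2H (cat.), neat, 140 °C, EtOH distilled off
Reagents that add atoms: none
Why: Johnson–Claisen rearrangement through a chair transition state with the carbinol methyl equatorial should transfer the carbinol chirality to the quaternary C4 (the new C–C bond forms on the face that carried oxygen) and leave an (E)-propenyl group as the future C18.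

Step 5
Reactants: 11 ethyl (3R,4E)-3-methyl-3-[3-(2-methyl-1,3-dioxolan-2-yl)propyl]hex-4-enoate
Product: 13 (3R,4E)-N-methoxy-N,3-dimethyl-3-(4-oxopentyl)hex-4-enamide, via ketal Weinreb amide 12 (not isolated)
Conditions: MeNHOMe·HCl, i-PrMgCl, THF, −15 °C → rt; then 1 M HCl, rt
Reagents that add atoms: N,O-dimethylhydroxylamine hydrochloride, CNOC.Cl; water, O
Why: Weinreb amidation of the ester by the magnesium amide followed by acid hydrolysis of the ketone ketal in the work-up should give the C6 amide and the free C10 methyl ketone without affecting C4.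

Step 6
Reactants: 13 (3R,4E)-N-methoxy-N,3-dimethyl-3-(4-oxopentyl)hex-4-enamide; 14 triethyl phosphonoacetate
Product: 15 ethyl (2E,7R,8E)-7-{2-[methoxy(methyl)amino]-2-oxoethyl}-3,7-dimethyldeca-2,8-dienoate
Conditions: NaH, THF, 0 °C → 50 °C
Reagents that add atoms: none
Why: Horner–Wadsworth–Emmons olefination of the methyl ketone should give mainly the (E)-enoate, the minor (Z)-isomer being removed by chromatography, while the Weinreb amide is inert to the phosphonate anion.

Step 7
Reactants: 15 ethyl (2E,7R,8E)-7-{2-[methoxy(methyl)amino]-2-oxoethyl}-3,7-dimethyldeca-2,8-dienoate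
Product: 16 ethyl (2E,7R)-7-formyl-9-[methoxy(methyl)amino]-3,7-dimethyl-9-oxonon-2-enoate
Conditions: O3, CH2Cl2, pyridine, −78 °C, Sudan Red 7B as end-point indicator; then Me2S
Reagents that add atoms: ozone, [O-][O+]=O
Why: Ozonolysis with reductive work-up should cleave the electron-rich disubstituted propenyl alkene far faster than the electron-poor trisubstituted enoate, leaving C18 as the aldehyde.

Step 8
Reactants: 16 ethyl (2E,7R)-7-formyl-9-[methoxy(methyl)amino]-3,7-dimethyl-9-oxonon-2-enoate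
Product: 17 ethyl (2E,7R)-7-(1,3-dioxolan-2-yl)-9-[methoxy(methyl)amino]-3,7-dimethyl-9-oxonon-2-enoate
Conditions: 1,2-bis(trimethylsilyloxy)ethane, TMSOTf (cat.), CH2Cl2, −78 → −20 °C
Reagents that add atoms: 1,2-bis(trimethylsilyloxy)ethane, C[Si](C)(C)OCCO[Si](C)(C)C
Why: Noyori acetalization should protect the hindered aldehyde under aprotic conditions that spare the ester and the amide.

Step 9
Reactants: 17 ethyl (2E,7R)-7-(1,3-dioxolan-2-yl)-9-[methoxy(methyl)amino]-3,7-dimethyl-9-oxonon-2-enoate; 18 prop-1-yn-1-ylmagnesium bromide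
Product: 19 ethyl (2E,7R)-7-(1,3-dioxolan-2-yl)-3,7-dimethyl-9-oxododec-2-en-10-ynoate
Conditions: THF, −20 → 0 °C; aq. NH4Cl
Reagents that add atoms: none
Why: Weinreb ketone synthesis with the alkynyl Grignard reagent should give the ynone, the conjugated β,β-disubstituted ethyl ester being far less electrophilic toward this weak nucleophile.

Step 10
Reactants: 19 ethyl (2E,7R)-7-(1,3-dioxolan-2-yl)-3,7-dimethyl-9-oxododec-2-en-10-ynoate
Product: 20 ethyl (2E,7R,10E)-7-(1,3-dioxolan-2-yl)-11-ethoxy-3,7-dimethyl-9-oxododeca-2,10-dienoate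
Conditions: EtOH, NaOEt (cat.), 0 °C → rt
Reagents that add atoms: ethanol, CCO
Why: Base-catalysed oxa-Michael addition of ethanol to the ynone should give the thermodynamically preferred (E)-β-ethoxy enone with oxygen only at C8.

Step 11
Reactants: 20 ethyl (2E,7R,10E)-7-(1,3-dioxolan-2-yl)-11-ethoxy-3,7-dimethyl-9-oxododeca-2,10-dienoate
Product: 21 ethyl (2E,7R,8Z,10E)-9-[(tert-butyldimethylsilyl)oxy]-7-(1,3-dioxolan-2-yl)-11-ethoxy-3,7-dimethyldodeca-2,8,10-trienoate
Conditions: LDA, THF, −78 °C; TBSCl, DMPU, −78 → 0 °C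
Reagents that add atoms: tert-butyldimethylsilyl chloride, CC(C)(C)[Si](C)(C)Cl
Why: Kinetic α′-deprotonation of the vinylogous ester at C5 and O-silylation should give the (Z)-silyl dienol ether with C4 trans to C7, because a cis arrangement of the quaternary carbon and the alkenyl group is strongly disfavoured.

Step 12
Reactants: 21 ethyl (2E,7R,8Z,10E)-9-[(tert-butyldimethylsilyl)oxy]-7-(1,3-dioxolan-2-yl)-11-ethoxy-3,7-dimethyldodeca-2,8,10-trienoate
Product: 23 ethyl 4α-(1,3-dioxolan-2-yl)-4β,8,10β-trimethyl-6-oxo-5αH-decal-7-ene-9β-carboxylate, via silyl enol ether cycloadduct 22 (not isolated)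
Conditions: PhMe (0.02 M), BHT, Et3N (cat.), 180 °C, sealed tube; then 1 M HCl, THF, 0 °C
Reagents that add atoms: none
Why: On heating, the electron-rich diene C5=C6–C7=C8 and the tethered enoate C9=C10 undergo a concerted but asynchronous normal-demand [4+2] cycloaddition in which C5–C10 bonding runs ahead of C8–C9, and acid then hydrolyses the silyl enol ether of 22 and eliminates ethanol to leave the C6 ketone and the C7=C8 alkene. The closest known reaction type is the intramolecular Diels–Alder reaction of 1-alkoxy-3-silyloxy-1,3-dienes with tethered α,β-unsaturated esters. Ring B is the six-membered cycloadduct ring itself, and ring A closes as a six-membered ring through the tether C1–C4 that links the diene terminus C5 to the dienophile carbon C10, in a chair-like trans-fused arrangement. C10 is set by the C4 stereocentre, whose branched dioxolanyl group takes the equatorial position away from the forming C5–C10 bond while the C4 methyl lies axial; C5 is set by the trans-fused transition state and, being α to the C6 ketone, can also settle to the trans fusion; C9 follows from the (E)-enoate with the ester endo and is the equatorial epimer that equilibration would also favour. The step needs diene-face selectivity and the trans-fused mode (regiochemistry is fixed by the tether): the first is secured by the size difference between dioxolanyl and methyl at C4, the second by the (E)-enoate with its ester endo, and cyclization is favoured over oligomerization by the fully substituted C4 and high dilution.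

Step 13
Reactants: 23 ethyl 4α-(1,3-dioxolan-2-yl)-4β,8,10β-trimethyl-6-oxo-5αH-decal-7-ene-9β-carboxylate
Product: 24 ethyl 4α-(1,3-dioxolan-2-yl)-7α,8α-epoxy-4β,8β,10β-trimethyl-6-oxo-5αH-decalin-9β-carboxylate
Conditions: t-BuOOH, Triton B (benzyltrimethylammonium hydroxide, cat.), THF, 0 °C → rt
Reagents that add atoms: tert-butyl hydroperoxide, CC(C)(C)OO
Why: Weitz–Scheffer nucleophilic epoxidation should deliver the peroxide to C8 from the α face, anti to the axial C10 methyl that shields the β face, giving the 7α,8α-epoxide.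

Step 14
Reactants: 24 ethyl 4α-(1,3-dioxolan-2-yl)-7α,8α-epoxy-4β,8β,10β-trimethyl-6-oxo-5αH-decalin-9β-carboxylate
Product: 25 ethyl 4α-(1,3-dioxolan-2-yl)-8α-hydroxy-4β,8β,10β-trimethyl-6-oxo-5αH-decalin-9β-carboxylate
Conditions: SmI2 (2.2 equiv), THF/MeOH, −78 °C
Reagents that add atoms: none
Why: Single-electron reductive opening of the α,β-epoxy ketone by SmI2 cleaves only the C7–O bond, so the C8–O bond and with it the 8α-hydroxy-8β-methyl configuration is retained.

Step 15
Reactants: 25 ethyl 4α-(1,3-dioxolan-2-yl)-8α-hydroxy-4β,8β,10β-trimethyl-6-oxo-5αH-decalin-9β-carboxylate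
Product: 26 4α-(1,3-dioxolan-2-yl)-9β-(hydroxymethyl)-4β,8β,10β-trimethyl-5αH-decalin-6α,8α-diol
Conditions: Li (excess), NH3(l)/THF, EtOH, −78 → −33 °C; NH4Cl
Reagents that add atoms: none
Why: Dissolving-metal reduction should convert the C6 ketone into the thermodynamically preferred equatorial 6α-alcohol (the axial 6β-alcohol would suffer two 1,3-diaxial methyl interactions) and reduce the ester to the primary alcohol in the same pot (Bouveault–Blanc reduction).

Step 16
Reactants: 26 4α-(1,3-dioxolan-2-yl)-9β-(hydroxymethyl)-4β,8β,10β-trimethyl-5αH-decalin-6α,8α-diol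
Product: 27 4α-(1,3-dioxolan-2-yl)-6α,8α-dihydroxy-4β,8β,10β-trimethyl-5αH-decalin-9β-carbaldehyde
Conditions: TEMPO (2,2,6,6-tetramethylpiperidine-1-oxyl, cat.), PhI(OAc)2, CH2Cl2, rt
Reagents that add atoms: none
Why: TEMPO-catalysed oxidation is selective for the primary alcohol over the hindered secondary and the tertiary hydroxyl and stops at the aldehyde.

Step 17
Reactants: 27 4α-(1,3-dioxolan-2-yl)-6α,8α-dihydroxy-4β,8β,10β-trimethyl-5αH-decalin-9β-carbaldehyde
Product: 28 4α-(1,3-dioxolan-2-yl)-4β,8β,10β-trimethyl-9β-vinyl-5αH-decalin-6α,8α-diol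
Conditions: Ph3PCH3Br, KHMDS (4 equiv of ylide), THF, 0 °C → rt
Reagents that add atoms: methyltriphenylphosphonium bromide, C[P+](c1ccccc1)(c1ccccc1)c1ccccc1.[Br-]
Why: Wittig methylenation with excess non-stabilised ylide should convert the hindered aldehyde into the vinyl group faster than base-induced retro-aldol cleavage, C9 already being the equatorial epimer.

Step 18
Reactants: 29 dimethyl (4R,5R)-2,2-dimethyl-1,3-dioxolane-4,5-dicarboxylate
Product: 30 (4R,5R)-N4,N5-dimethoxy-N4,N5,2,2-tetramethyl-1,3-dioxolane-4,5-dicarboxamide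
Conditions: MeNHOMe·HCl, i-PrMgCl, THF, −20 °C
Reagents that add atoms: N,O-dimethylhydroxylamine hydrochloride, CNOC.Cl
Why: Weinreb amidation of both esters of the L-tartrate acetonide should proceed without epimerization and supplies C14 and C15 with the required threo configuration.

Step 19
Reactants: 30 (4R,5R)-N4,N5-dimethoxy-N4,N5,2,2-tetramethyl-1,3-dioxolane-4,5-dicarboxamide
Product: 31 (4R,5R)-5-acetyl-N-methoxy-N,2,2-trimethyl-1,3-dioxolane-4-carboxamide
Conditions: MeMgBr (1.1 equiv), THF, −78 → 0 °C; aq. NH4Cl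
Reagents that add atoms: methylmagnesium bromide, C[Mg]Br
Why: Weinreb ketone synthesis with one equivalent of Grignard reagent should stop at mono-addition, since the magnesium chelate of the first tetrahedral intermediate deactivates the neighbouring amide and the ketone is released only on work-up.

Step 20
Reactants: 31 (4R,5R)-5-acetyl-N-methoxy-N,2,2-trimethyl-1,3-dioxolane-4-carboxamide
Product: 32 1-{(4R,5R)-5-[methoxy(methyl)carbamoyl]-2,2-dimethyl-1,3-dioxolan-4-yl}vinyl trifluoromethanesulfonate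
Conditions: KHMDS, THF, −78 °C; PhNTf2
Reagents that add atoms: N-phenylbis(trifluoromethanesulfonimide), O=S(=O)(N(c1ccccc1)S(=O)(=O)C(F)(F)F)C(F)(F)F
Why: Kinetic deprotonation of the methyl ketone at the methyl group and O-triflation (enol triflate formation) should give the 1,1-disubstituted vinyl triflate that carries C13 and its methylene without disturbing the ring stereocentres.

Step 21
Reactants: 32 1-{(4R,5R)-5-[methoxy(methyl)carbamoyl]-2,2-dimethyl-1,3-dioxolan-4-yl}vinyl trifluoromethanesulfonate; 33 ethyl propiolate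
Product: 35 ethyl 4-{(4R,5R)-2,2-dimethyl-5-[1-(trifluoromethylsulfonyloxy)vinyl]-1,3-dioxolan-4-yl}-4-oxobut-2-ynoate, via lithium acetylide 34 (not isolated)
Conditions: 33, LiHMDS, THF, −78 °C; then 32, −78 °C; aq. NH4Cl
Reagents that add atoms: none
Why: Acylation of the lithium acetylide by the Weinreb amide (Weinreb ketone synthesis) should give the γ-oxo ynoate at −78 °C, a temperature at which the vinyl triflate is inert.

Step 22
Reactants: 35 ethyl 4-{(4R,5R)-2,2-dimethyl-5-[1-(trifluoromethylsulfonyloxy)vinyl]-1,3-dioxolan-4-yl}-4-oxobut-2-ynoate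
Product: 36 ethyl (4R)-4-{(4S,5R)-2,2-dimethyl-5-[1-(trifluoromethylsulfonyloxy)vinyl]-1,3-dioxolan-4-yl}-4-hydroxybut-2-ynoate
Conditions: (S)-Alpine-Borane (B-isopinocampheyl-9-BBN from (−)-α-pinene), THF, rt
Reagents that add atoms: none
Why: Midland reduction of the γ-oxo ynoate, with the alkynyl group as the small substituent, should give with the (S)-reagent the (R)-carbinol at C16, which is also the Felkin–Anh product syn to the C15 oxygen.

Step 23
Reactants: 36 ethyl (4R)-4-{(4S,5R)-2,2-dimethyl-5-[1-(trifluoromethylsulfonyloxy)vinyl]-1,3-dioxolan-4-yl}-4-hydroxybut-2-ynoate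
Product: 38 1-{(4R,5S)-2,2-dimethyl-5-[(2R)-3-methyl-5-oxo-2,5-dihydrofuran-2-yl]-1,3-dioxolan-4-yl}vinyl trifluoromethanesulfonate, via hydroxy enoate 37 (not isolated)
Conditions: Me2CuLi (from MeLi, CuI; 3 equiv), THF, −78 °C; aq. NH4Cl, rt
Reagents that add atoms: lithium dimethylcuprate, [Li+].C[Cu-]C
Why: syn-Carbocupration of the ynoate puts methyl and hydrogen cis, so the ester is cis to the carbinol and the (Z)-hydroxy enoate lactonizes to the β-methyl butenolide with C16 unchanged, the conjugate addition at −78 °C being much faster than cuprate coupling with the triflate.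

Step 24
Reactants: 28 4α-(1,3-dioxolan-2-yl)-4β,8β,10β-trimethyl-9β-vinyl-5αH-decalin-6α,8α-diol; 38 1-{(4R,5S)-2,2-dimethyl-5-[(2R)-3-methyl-5-oxo-2,5-dihydrofuran-2-yl]-1,3-dioxolan-4-yl}vinyl trifluoromethanesulfonate
Product: 40 18,18-ethylenedioxy-14,15-O-isopropylidene derivative of the target, via alkylborane 39 (not isolated)
Conditions: 9-BBN (4 equiv), THF, rt → 50 °C; aq. K3PO4; then 38, Pd(dppf)Cl2 (5 mol %), AsPh3, DMF, rt
Reagents that add atoms: none
Why: anti-Markovnikov hydroboration of the vinyl group and B-alkyl Suzuki–Miyaura coupling with the enol triflate should form the C12–C13 bond and the 1,1-disubstituted alkene without touching any stereocentre.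

Step 25
Reactants: 40 18,18-ethylenedioxy-14,15-O-isopropylidene derivative of the target
Product: 41 CNP0156243.1 (target)
Conditions: 1 M HCl, THF, rt
Reagents that add atoms: water, O
Why: Acid hydrolysis of the acetonide and of the dioxolane frees the 14,15-diol and the C18 aldehyde in one operation, the 6α-hydroxyl trapping the intermediate oxocarbenium as a cyclic acetal that hydrolyses readily.

Compound list
1 | 2-(3-chloropropyl)-2-methyl-1,3-dioxolane | CC1(CCCCl)OCCO1 | starting material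
2 | ethyl but-2-ynoate | CCOC(=O)C#CC | starting material
3 | [3-(2-methyl-1,3-dioxolan-2-yl)propyl]magnesium chloride | CC1(CCC[Mg]Cl)OCCO1 | intermediate
4 | [3-(2-methyl-1,3-dioxolan-2-yl)propyl]copper | CC1(CCC[Cu])OCCO1 | intermediate
5 | ethyl (E)-3-methyl-6-(2-methyl-1,3-dioxolan-2-yl)hex-2-enoate | CCOC(=O)/C=C(\C)CCCC1(C)OCCO1 | intermediate
6 | (E)-N-methoxy-N,3-dimethyl-6-(2-methyl-1,3-dioxolan-2-yl)hex-2-enamide | CON(C)C(=O)/C=C(\C)CCCC1(C)OCCO1 | intermediate
7 | (E)-4-methyl-7-(2-methyl-1,3-dioxolan-2-yl)hept-3-en-2-one | CC(=O)/C=C(\C)CCCC1(C)OCCO1 | intermediate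
8 | (2R,3E)-4-methyl-7-(2-methyl-1,3-dioxolan-2-yl)hept-3-en-2-ol | C[C@@H](O)/C=C(\C)CCCC1(C)OCCO1 | intermediate
9 | triethyl orthoacetate | CCOC(C)(OCC)OCC | starting material
10 | 1-ethoxyvinyl ether of 8 (mixed ketene acetal) | C=C(OCC)O[C@H](C)/C=C(\C)CCCC1(C)OCCO1 | intermediate
11 | ethyl (3R,4E)-3-methyl-3-[3-(2-methyl-1,3-dioxolan-2-yl)propyl]hex-4-enoate | CCOC(=O)C[C@@](C)(CCCC1(C)OCCO1)/C=C/C | intermediate
12 | (3R,4E)-N-methoxy-N,3-dimethyl-3-[3-(2-methyl-1,3-dioxolan-2-yl)propyl]hex-4-enamide | CON(C)C(=O)C[C@@](C)(CCCC1(C)OCCO1)/C=C/C | intermediate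
13 | (3R,4E)-N-methoxy-N,3-dimethyl-3-(4-oxopentyl)hex-4-enamide | CON(C)C(=O)C[C@@](C)(CCCC(C)=O)/C=C/C | intermediate
14 | triethyl phosphonoacetate | CCOC(=O)CP(=O)(OCC)OCC | starting material
15 | ethyl (2E,7R,8E)-7-{2-[methoxy(methyl)amino]-2-oxoethyl}-3,7-dimethyldeca-2,8-dienoate | CCOC(=O)/C=C(\C)CCC[C@](C)(CC(=O)N(C)OC)/C=C/C | intermediate
16 | ethyl (2E,7R)-7-formyl-9-[methoxy(methyl)amino]-3,7-dimethyl-9-oxonon-2-enoate | CCOC(=O)/C=C(\C)CCC[C@](C)(CC(=O)N(C)OC)C=O | intermediate
17 | ethyl (2E,7R)-7-(1,3-dioxolan-2-yl)-9-[methoxy(methyl)amino]-3,7-dimethyl-9-oxonon-2-enoate | CCOC(=O)/C=C(\C)CCC[C@](C)(CC(=O)N(C)OC)C1OCCO1 | intermediate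
18 | prop-1-yn-1-ylmagnesium bromide | CC#C[Mg]Br | starting material
19 | ethyl (2E,7R)-7-(1,3-dioxolan-2-yl)-3,7-dimethyl-9-oxododec-2-en-10-ynoate | CCOC(=O)/C=C(\C)CCC[C@](C)(CC(=O)C#CC)C1OCCO1 | intermediate
20 | ethyl (2E,7R,10E)-7-(1,3-dioxolan-2-yl)-11-ethoxy-3,7-dimethyl-9-oxododeca-2,10-dienoate | CCOC(=O)/C=C(\C)CCC[C@](C)(CC(=O)/C=C(\C)OCC)C1OCCO1 | intermediate
21 | ethyl (2E,7R,8Z,10E)-9-[(tert-butyldimethylsilyl)oxy]-7-(1,3-dioxolan-2-yl)-11-ethoxy-3,7-dimethyldodeca-2,8,10-trienoate (key-step precursor) | CCOC(=O)/C=C(\C)CCC[C@@](C)(C1OCCO1)/C=C(O[Si](C)(C)C(C)(C)C)/C=C(\C)OCC | intermediate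
22 | ethyl 6-[(tert-butyldimethylsilyl)oxy]-4α-(1,3-dioxolan-2-yl)-8-ethoxy-4β,8,10β-trimethyl-5αH-decal-6-ene-9β-carboxylate (C8 configuration immaterial) | CCOC(=O)[C@@H]1[C@@]2(C)CCC[C@@](C)(C3OCCO3)[C@@H]2C(O[Si](C)(C)C(C)(C)C)=CC1(C)OCC | intermediate
23 | ethyl 4α-(1,3-dioxolan-2-yl)-4β,8,10β-trimethyl-6-oxo-5αH-decal-7-ene-9β-carboxylate (key-step product) | CCOC(=O)[C@@H]1[C@@]2(C)CCC[C@@](C)(C3OCCO3)[C@@H]2C(=O)C=C1C | intermediate
24 | ethyl 4α-(1,3-dioxolan-2-yl)-7α,8α-epoxy-4β,8β,10β-trimethyl-6-oxo-5αH-decalin-9β-carboxylate | CCOC(=O)[C@@H]1[C@@]2(C)CCC[C@@](C)(C4OCCO4)[C@@H]2C(=O)[C@H]3O[C@@]13C | intermediate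
25 | ethyl 4α-(1,3-dioxolan-2-yl)-8α-hydroxy-4β,8β,10β-trimethyl-6-oxo-5αH-decalin-9β-carboxylate | CCOC(=O)[C@@H]1[C@@]2(C)CCC[C@@](C)(C3OCCO3)[C@@H]2C(=O)C[C@@]1(C)O | intermediate
26 | 4α-(1,3-dioxolan-2-yl)-9β-(hydroxymethyl)-4β,8β,10β-trimethyl-5αH-decalin-6α,8α-diol | OC[C@@H]1[C@@]2(C)CCC[C@@](C)(C3OCCO3)[C@@H]2[C@@H](O)C[C@@]1(C)O | intermediate
27 | 4α-(1,3-dioxolan-2-yl)-6α,8α-dihydroxy-4β,8β,10β-trimethyl-5αH-decalin-9β-carbaldehyde | O=C[C@@H]1[C@@]2(C)CCC[C@@](C)(C3OCCO3)[C@@H]2[C@@H](O)C[C@@]1(C)O | intermediate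
28 | 4α-(1,3-dioxolan-2-yl)-4β,8β,10β-trimethyl-9β-vinyl-5αH-decalin-6α,8α-diol | C=C[C@@H]1[C@@]2(C)CCC[C@@](C)(C3OCCO3)[C@@H]2[C@@H](O)C[C@@]1(C)O | intermediate
29 | dimethyl (4R,5R)-2,2-dimethyl-1,3-dioxolane-4,5-dicarboxylate (L-tartrate acetonide) | COC(=O)[C@@H]1OC(C)(C)O[C@H]1C(=O)OC | starting material
30 | (4R,5R)-N4,N5-dimethoxy-N4,N5,2,2-tetramethyl-1,3-dioxolane-4,5-dicarboxamide | CON(C)C(=O)[C@@H]1OC(C)(C)O[C@H]1C(=O)N(C)OC | intermediate
31 | (4R,5R)-5-acetyl-N-methoxy-N,2,2-trimethyl-1,3-dioxolane-4-carboxamide | CC(=O)[C@@H]1OC(C)(C)O[C@H]1C(=O)N(C)OC | intermediate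
32 | 1-{(4R,5R)-5-[methoxy(methyl)carbamoyl]-2,2-dimethyl-1,3-dioxolan-4-yl}vinyl trifluoromethanesulfonate | C=C(OS(=O)(=O)C(F)(F)F)[C@@H]1OC(C)(C)O[C@H]1C(=O)N(C)OC | intermediate
33 | ethyl propiolate | C#CC(=O)OCC | starting material
34 | lithium 3-ethoxy-3-oxoprop-1-yn-1-ide | [Li]C#CC(=O)OCC | intermediate
35 | ethyl 4-{(4R,5R)-2,2-dimethyl-5-[1-(trifluoromethylsulfonyloxy)vinyl]-1,3-dioxolan-4-yl}-4-oxobut-2-ynoate | C=C(OS(=O)(=O)C(F)(F)F)[C@@H]1OC(C)(C)O[C@H]1C(=O)C#CC(=O)OCC | intermediate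
36 | ethyl (4R)-4-{(4S,5R)-2,2-dimethyl-5-[1-(trifluoromethylsulfonyloxy)vinyl]-1,3-dioxolan-4-yl}-4-hydroxybut-2-ynoate | C=C(OS(=O)(=O)C(F)(F)F)[C@@H]1OC(C)(C)O[C@H]1[C@H](O)C#CC(=O)OCC | intermediate
37 | ethyl (2Z,4R)-4-{(4S,5R)-2,2-dimethyl-5-[1-(trifluoromethylsulfonyloxy)vinyl]-1,3-dioxolan-4-yl}-4-hydroxy-3-methylbut-2-enoate | C=C(OS(=O)(=O)C(F)(F)F)[C@@H]1OC(C)(C)O[C@H]1[C@H](O)/C(C)=C\C(=O)OCC | intermediate
38 | 1-{(4R,5S)-2,2-dimethyl-5-[(2R)-3-methyl-5-oxo-2,5-dihydrofuran-2-yl]-1,3-dioxolan-4-yl}vinyl trifluoromethanesulfonate | C=C(OS(=O)(=O)C(F)(F)F)[C@@H]1OC(C)(C)O[C@H]1[C@@H]2OC(=O)C=C2C | intermediate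
39 | 9-[2-(decalin-9β-yl)ethyl]-9-borabicyclo[3.3.1]nonane derived from 28 (boron on C12) | B1(CC[C@@H]3[C@@]4(C)CCC[C@@](C)(C5OCCO5)[C@@H]4[C@@H](O)C[C@@]3(C)O)C2CCCC1CCC2 | intermediate
40 | 18,18-ethylenedioxy-14,15-O-isopropylidene derivative of the target | C=C(CC[C@@H]1[C@@]2(C)CCC[C@@](C)(C3OCCO3)[C@@H]2[C@@H](O)C[C@@]1(C)O)[C@@H]4OC(C)(C)O[C@H]4[C@@H]5OC(=O)C=C5C | intermediate
41 | CNP0156243.1: (5R)-5-[(1R,2S)-1,2-dihydroxy-3-methylidene-5-(4α-formyl-6α,8α-dihydroxy-4β,8β,10β-trimethyl-5αH-decalin-9β-yl)pentyl]-4-methylfuran-2(5H)-one | C=C(CC[C@@H]1[C@@]2(C)CCC[C@@](C)(C=O)[C@@H]2[C@@H](O)C[C@@]1(C)O)[C@H](O)[C@@H](O)[C@@H]1OC(=O)C=C1C | target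

Total step count: 25.
Longest linear sequence: 19 steps (steps 1–17, 24 and 25); the side-chain branch is steps 18–23.

Steps most likely to fail

1. Step 12 (key step). What may go wrong: loss of the silyl dienol ether by desilylation or hydrogen shift before cycloaddition, slow bond formation at the fully substituted C10, or competition from the cis-fused mode, which would give the wrong C4/C10 relationship. Fallback: an anionic intramolecular double Michael sequence that forms the same two bonds stepwise. It sets out from 20: LiHMDS (THF, −78 → 0 °C) generates the α′-enolate, which adds to the enoate (C5–C10, ring A) and after a proton quench should give the cyclohexane keto ester F1. KOt-Bu (THF) then adds the ester enolate at C9 to C8 of the β-ethoxy enone with loss of ethoxide (ring B), and the sequence comes back to the route at 23.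

2. Step 15. What may go wrong: retro-aldol cleavage of the β-alkoxide ketone, or incomplete ester reduction through enolization, in the strongly basic dissolving-metal medium. Fallback: the two reductions are separated. From 25, LiAlH4 (THF, 0 °C) reduces ester and ketone to the 6β,8α,11-triol F2. Dess–Martin periodinane oxidises both the primary and the secondary alcohol to the keto aldehyde F3. Wittig methylenation, selective for the aldehyde over the hindered C6 ketone, gives the vinyl ketone F4. Li/NH3, now with no ester present, reduces the ketone to the equatorial 6α-alcohol and returns to the route at 28.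

3. Step 24. What may go wrong: base-induced γ-deprotonation of the butenolide during the coupling, with epimerization at C16 or β-elimination of the C15 oxygen, or incomplete hydroboration of the hindered vinyl group. Fallback: the coupling is run before the butenolide exists. The 9-BBN adduct of 28 is coupled under the same conditions with the base-stable enol triflate 32 to give the coupled Weinreb amide F5. Excess lithium acetylide 34 gives the coupled ynone F6, (S)-Alpine-Borane gives the coupled propargylic alcohol F7, and Me2CuLi with lactonization returns to the route at 40.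

Further compounds
F1 | step 12 | ethyl 2-[2-((E)-3-ethoxybut-2-enoyl)-3-(1,3-dioxolan-2-yl)-1,3-dimethylcyclohexyl]acetate with the C4, C5 and C10 configuration of 23 | CCOC(=O)C[C@@]1(C)CCC[C@@](C)(C2OCCO2)[C@@H]1C(=O)/C=C(\C)OCC
F2 | step 15 | 4α-(1,3-dioxolan-2-yl)-9β-(hydroxymethyl)-4β,8β,10β-trimethyl-5αH-decalin-6β,8α-diol | OC[C@@H]1[C@@]2(C)CCC[C@@](C)(C3OCCO3)[C@@H]2[C@H](O)C[C@@]1(C)O
F3 | step 15 | 4α-(1,3-dioxolan-2-yl)-8α-hydroxy-4β,8β,10β-trimethyl-6-oxo-5αH-decalin-9β-carbaldehyde | O=C[C@@H]1[C@@]2(C)CCC[C@@](C)(C3OCCO3)[C@@H]2C(=O)C[C@@]1(C)O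
F4 | step 15 | 4α-(1,3-dioxolan-2-yl)-8α-hydroxy-4β,8β,10β-trimethyl-9β-vinyl-5αH-decalin-6-one | C=C[C@@H]1[C@@]2(C)CCC[C@@](C)(C3OCCO3)[C@@H]2C(=O)C[C@@]1(C)O
F5 | step 24 | Weinreb amide from coupling of 39 with 32 (C13–C15 unit attached at C12, amide at C16) | C=C(CC[C@@H]1[C@@]2(C)CCC[C@@](C)(C3OCCO3)[C@@H]2[C@@H](O)C[C@@]1(C)O)[C@@H]4OC(C)(C)O[C@H]4C(=O)N(C)OC
F6 | step 24 | coupled γ-oxo ynoate (ethyl 4-oxobut-2-ynoate at C16) | C=C(CC[C@@H]1[C@@]2(C)CCC[C@@](C)(C3OCCO3)[C@@H]2[C@@H](O)C[C@@]1(C)O)[C@@H]4OC(C)(C)O[C@H]4C(=O)C#CC(=O)OCC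
F7 | step 24 | coupled (16R)-propargylic alcohol (ethyl 4-hydroxybut-2-ynoate at C16) | C=C(CC[C@@H]1[C@@]2(C)CCC[C@@](C)(C3OCCO3)[C@@H]2[C@@H](O)C[C@@]1(C)O)[C@@H]4OC(C)(C)O[C@H]4[C@H](O)C#CC(=O)OCC
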